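**Strategy.** The plan cuts the C8–C9 bond of ring B (C6–C11). The exocyclic methylene C7=C14 stands 1,3 to the carbinol C9, which is flanked by the brominated C10: the signature of a type-two intramolecular carbonyl-ene reaction. An isopropenyl group on the spiro carbon C6 attacks an α-bromo aldehyde; one operation closes ring B, moves the double bond to C7=C14 and sets C9 from C10. The precursor is a monocyclic cyclohexane that already holds the ring A trans-bromochloride (installed through a temporary bromo-ether bridge from a carbinol on C6), the quaternary C6 (asymmetric Diels–Alder reaction) and C10 (organocatalytic bromination).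

Key step: step 11

Locants: chamigrane numbering is used throughout. Ring A is C1–C6 (C2 bears Br, C3 bears Cl and CH3, C6 is the spiro carbon). Ring B is C6–C11 (C7 bears the exocyclic CH2 = C14, C9 bears OH, C10 bears Br, C11 bears two CH3).

Assumption: the absolute sense of induction of the two chiral catalysts (steps 2 and 10) is taken as drawn; if either proves opposite with these substrates, its enantiomer is used.

Step 1
Reactants: 1 ketopantolactone (4,4-dimethyloxolane-2,3-dione)
Product: 2 4,4-dimethyl-3-methylideneoxolan-2-one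
Conditions: Ph3PCH3Br, KN(SiMe3)2, THF, −78 °C to rt
Reagents that add atoms: methyltriphenylphosphonium bromide, C[P+](c1ccccc1)(c1ccccc1)c1ccccc1.[Br-]
Why: Wittig methylenation of the non-enolisable, highly electrophilic ketone carbonyl next to the much less reactive lactone carbonyl; no stereocenter is formed.

Step 2
Reactants: 2 4,4-dimethyl-3-methylideneoxolan-2-one; 3 isoprene (2-methylbuta-1,3-diene)
Product: 4 (5R)-4,4,8-trimethyl-2-oxaspiro[4.5]dec-7-en-1-one
Conditions: (S)-1-(2-methylphenyl)-3,3-diphenyltetrahydro-1H,3H-pyrrolo[1,2-c][1,3,2]oxazaborole protonated with HNTf2 (20 mol %), isoprene (5 equiv), CH2Cl2, −40 to 0 °C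
Reagents that add atoms: none
Why: Catalytic enantioselective Diels–Alder reaction under a protonated chiral oxazaborolidine; the diene adds with the usual para orientation (ring methyl 1,4 to the new quaternary carbon), and the catalyst-bound lactone carbonyl leaves one face of the exocyclic alkene open, which sets the spiro carbon (C6 of the target) as R.

Step 3
Reactants: 4 (5R)-4,4,8-trimethyl-2-oxaspiro[4.5]dec-7-en-1-one
Product: 6 2-[(1R)-1-(1-hydroxy-2-methylpropan-2-yl)-4-methylcyclohex-3-en-1-yl]propan-2-ol, via hydroxy ketone 5 (not isolated)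
Conditions: MeLi (4 equiv), CeCl3 (4 equiv), THF, −78 to 0 °C; NH4Cl (aq)
Reagents that add atoms: methyllithium, [Li]C
Why: Double 1,2-addition of the organocerium reagent to the hindered lactone (CeCl3 suppresses enolisation of the intermediate methyl ketone) opens the temporary lactone ring to the tertiary carbinol at C7 and the primary alcohol at C10, with C6 untouched.

Step 4
Reactants: 6 2-[(1R)-1-(1-hydroxy-2-methylpropan-2-yl)-4-methylcyclohex-3-en-1-yl]propan-2-ol
Product: 8 (5R)-1,1,4,4,8-pentamethyl-2-oxaspiro[4.5]dec-7-en-3-ol, via hydroxy aldehyde 7 (not isolated)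
Conditions: (COCl)2, DMSO, CH2Cl2, −78 °C; Et3N, −78 °C to rt
Reagents that add atoms: none
Why: Swern oxidation can only touch the primary neopentyl alcohol, and the aldehyde is trapped by the neighbouring tertiary hydroxyl as a five-membered lactol whose two anomers are of no consequence.

Step 5
Reactants: 8 (5R)-1,1,4,4,8-pentamethyl-2-oxaspiro[4.5]dec-7-en-3-ol
Product: 9 2-[(1R)-4-methyl-1-(2-methylbut-3-en-2-yl)cyclohex-3-en-1-yl]propan-2-ol
Conditions: Ph3PCH3Br (3 equiv), KOtBu (3 equiv), THF, 0 °C to reflux
Reagents that add atoms: methyltriphenylphosphonium bromide, C[P+](c1ccccc1)(c1ccccc1)c1ccccc1.[Br-]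
Why: Wittig methylenation of the open hydroxy aldehyde form of the lactol (the ylide also serves as the base that opens it) turns C10 into the vinyl group that later carries C9.

Step 6
Reactants: 9 2-[(1R)-4-methyl-1-(2-methylbut-3-en-2-yl)cyclohex-3-en-1-yl]propan-2-ol
Product: 10 (1S,4R,6S)-6-bromo-1,3,3-trimethyl-4-(2-methylbut-3-en-2-yl)-2-oxabicyclo[2.2.2]octane
Conditions: NBS, NaHCO3, CH2Cl2, 0 °C, dark
Reagents that add atoms: N-bromosuccinimide, O=C1CCC(=O)N1Br
Why: Bromoetherification (the reaction type that turns α-terpineol into a bromo-cineole): of the two reversibly formed bromonium ions only the one on the face of C11 can be opened at the Markovnikov carbon C3 by the tethered C7 hydroxyl, so C2–Br ends anti to the ether oxygen (2S) and C3–O on the C7 face (3S), both fixed by C6 through the temporary 2-oxabicyclo[2.2.2]octane ring, while the hindered vinyl group is left alone.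

Step 7
Reactants: 10 (1S,4R,6S)-6-bromo-1,3,3-trimethyl-4-(2-methylbut-3-en-2-yl)-2-oxabicyclo[2.2.2]octane
Product: 12 (1S,2S,4S)-2-bromo-1-methyl-4-(2-methylbut-3-en-2-yl)-4-(prop-1-en-2-yl)cyclohexan-1-ol, via silyl ether 11 (not isolated)
Conditions: Me3SiOTf (1.5 equiv), 2,6-lutidine (2.5 equiv), CH2Cl2, −78 to 0 °C; then 1 M HCl, THF, 0 °C
Reagents that add atoms: none
Why: Silyl triflate-induced E1-type cleavage of a tertiary alkyl ether (the reaction type used to remove tert-butyl ethers): the silyloxonium ion should ionise at the C7–O bond, which is relieved of strain and has six β-hydrogens, and not at the C3–O bond, which the β-bromine deactivates, so that lutidine takes a methyl proton and C7 becomes the isopropenyl group while C2, C3 and C6 stay as they are; the tertiary silyl ether is then hydrolysed under acid, where the bromohydrin cannot close to an epoxide.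

Step 8
Reactants: 12 (1S,2S,4S)-2-bromo-1-methyl-4-(2-methylbut-3-en-2-yl)-4-(prop-1-en-2-yl)cyclohexan-1-ol
Product: 13 (1S,2S,4S)-2-bromo-1-chloro-1-methyl-4-(2-methylbut-3-en-2-yl)-4-(prop-1-en-2-yl)cyclohexane
Conditions: SOCl2 (1.5 equiv), CH2Cl2, −20 to 0 °C
Reagents that add atoms: thionyl chloride, O=S(Cl)Cl
Why: Chlorodehydroxylation of a tertiary alcohol with neighbouring-group participation: the chlorosulfite ionises to the bromonium ion bridged from the C2 bromine on its own face, and chloride returns to the tertiary carbon C3 anti to bromine, i.e. from the face the oxygen left, so that C3 is substituted with net retention (3S) and bromine and chlorine end trans.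

Step 9
Reactants: 13 (1S,2S,4S)-2-bromo-1-chloro-1-methyl-4-(2-methylbut-3-en-2-yl)-4-(prop-1-en-2-yl)cyclohexane
Product: 14 3-[(1S,3S,4S)-3-bromo-4-chloro-4-methyl-1-(prop-1-en-2-yl)cyclohexyl]-3-methylbutanal
Conditions: PdCl2(PhCN)2 (10 mol %), CuCl2·2H2O (10 mol %), AgNO2 (5 mol %), O2 (1 atm), tBuOH/MeNO2 15:1, rt
Reagents that add atoms: dioxygen, O=O
Why: Aldehyde-selective (anti-Markovnikov) Wacker oxidation with nitrite co-catalysis, a reaction type established for vinyl groups on quaternary carbons; the 1,1-disubstituted isopropenyl group and the alkyl halides should not react and no stereocenter is touched.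

Step 10
Reactants: 14 3-[(1S,3S,4S)-3-bromo-4-chloro-4-methyl-1-(prop-1-en-2-yl)cyclohexyl]-3-methylbutanal
Product: 15 (2S)-2-bromo-3-[(1S,3S,4S)-3-bromo-4-chloro-4-methyl-1-(prop-1-en-2-yl)cyclohexyl]-3-methylbutanal
Conditions: (2R,5R)-2,5-diphenylpyrrolidine (20 mol %), 4,4-dibromo-2,6-di-tert-butylcyclohexa-2,5-dien-1-one (1.2 equiv), PhCO2H (20 mol %), H2O (2 equiv), CH2Cl2/pentane 1:1, −40 °C
Reagents that add atoms: 4,4-dibromo-2,6-di-tert-butylcyclohexa-2,5-dien-1-one, CC(C)(C)C1=CC(Br)(Br)C=C(C(C)(C)C)C1=O
Why: Enamine-catalysed enantioselective α-bromination of an aldehyde: the C2-symmetric pyrrolidine shields one face of the E-enamine, so C10 is set as S by the catalyst alone (the ring stereocenters are too remote to interfere), and the crowded α-bromo aldehyde should neither brominate twice nor epimerise before use.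

Step 11
Reactants: 15 (2S)-2-bromo-3-[(1S,3S,4S)-3-bromo-4-chloro-4-methyl-1-(prop-1-en-2-yl)cyclohexyl]-3-methylbutanal
Product: 16 (2S,3R,6S,8S,9S)-2,8-dibromo-9-chloro-1,1,9-trimethyl-5-methylidenespiro[5.5]undecan-3-ol
Conditions: Me2AlCl (2 equiv, 1 M in hexanes), CH2Cl2, −78 to −30 °C; 1 M HCl work-up
Reagents that add atoms: none
Why: Me2AlCl complexes the aldehyde, the terminal carbon of the isopropenyl group (C8) attacks C9 and a hydrogen of the allylic methyl group passes to the carbonyl oxygen through a six-membered array, so that the double bond moves to C7=C14 and the aluminium alkoxide forms with loss of methane. The closest known reaction type is the type-two intramolecular carbonyl-ene cyclisation of 5-methylhex-5-enals to 3-methylenecyclohexanols under Me2AlCl. Ring B closes as a six-membered chair by attack of the alkene terminus on the carbonyl carbon (alkene endocyclic, carbonyl exocyclic to the forming ring), helped by the two quaternary centres C6 and C11. C9 is the only new stereocenter and is controlled by C10: bromine sits equatorial and antiperiplanar to the forming C8–C9 bond (polar Felkin–Anh arrangement), and the oxygen has to be axial to reach the methyl hydrogen, which places the hydroxyl cis to bromine (9R in chamigrane numbering). The step needs chemoselectivity for the ene path over methyl transfer from aluminium and over ionisation of the tertiary chloride; the activation of the aldehyde by the α-bromine, the gem-dialkyl compression and the low temperature should secure it.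

**Compound list**

1 | ketopantolactone, 4,4-dimethyloxolane-2,3-dione | CC1(C)COC(=O)C1=O | starting material
2 | 4,4-dimethyl-3-methylideneoxolan-2-one | C=C1C(=O)OCC1(C)C | intermediate
3 | isoprene, 2-methylbuta-1,3-diene | C=CC(C)=C | starting material
4 | (5R)-4,4,8-trimethyl-2-oxaspiro[4.5]dec-7-en-1-one | CC1=CC[C@@]2(CC1)C(=O)OCC2(C)C | intermediate
5 | 1-[(1R)-1-(1-hydroxy-2-methylpropan-2-yl)-4-methylcyclohex-3-en-1-yl]ethan-1-one (hydroxy ketone, present as its alkoxide) | CC1=CC[C@@](C(C)=O)(C(C)(C)CO)CC1 | intermediate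
6 | 2-[(1R)-1-(1-hydroxy-2-methylpropan-2-yl)-4-methylcyclohex-3-en-1-yl]propan-2-ol | CC1=CC[C@@](C(C)(C)O)(C(C)(C)CO)CC1 | intermediate
7 | 2-[(1R)-1-(2-hydroxypropan-2-yl)-4-methylcyclohex-3-en-1-yl]-2-methylpropanal (hydroxy aldehyde) | CC1=CC[C@@](C(C)(C)O)(C(C)(C)C=O)CC1 | intermediate
8 | (5R)-1,1,4,4,8-pentamethyl-2-oxaspiro[4.5]dec-7-en-3-ol (lactol, both C3 epimers) | CC1=CC[C@@]2(CC1)C(C)(C)OC(O)C2(C)C | intermediate
9 | 2-[(1R)-4-methyl-1-(2-methylbut-3-en-2-yl)cyclohex-3-en-1-yl]propan-2-ol | CC1=CC[C@@](C(C)(C)O)(C(C)(C)C=C)CC1 | intermediate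
10 | (1S,4R,6S)-6-bromo-1,3,3-trimethyl-4-(2-methylbut-3-en-2-yl)-2-oxabicyclo[2.2.2]octane (Br anti to the ether oxygen) | C=CC(C)(C)[C@]12CC[C@](C)(OC1(C)C)[C@@H](Br)C2 | intermediate
11 | {[(1S,2S,4S)-2-bromo-1-methyl-4-(2-methylbut-3-en-2-yl)-4-(prop-1-en-2-yl)cyclohexyl]oxy}trimethylsilane (silyl ether) | C=CC(C)(C)[C@@]1(C(C)=C)CC[C@](C)(O[Si](C)(C)C)[C@@H](Br)C1 | intermediate
12 | (1S,2S,4S)-2-bromo-1-methyl-4-(2-methylbut-3-en-2-yl)-4-(prop-1-en-2-yl)cyclohexan-1-ol | C=CC(C)(C)[C@@]1(C(C)=C)CC[C@](C)(O)[C@@H](Br)C1 | intermediate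
13 | (1S,2S,4S)-2-bromo-1-chloro-1-methyl-4-(2-methylbut-3-en-2-yl)-4-(prop-1-en-2-yl)cyclohexane | C=CC(C)(C)[C@@]1(C(C)=C)CC[C@](C)(Cl)[C@@H](Br)C1 | intermediate
14 | 3-[(1S,3S,4S)-3-bromo-4-chloro-4-methyl-1-(prop-1-en-2-yl)cyclohexyl]-3-methylbutanal | O=CCC(C)(C)[C@@]1(C(C)=C)CC[C@](C)(Cl)[C@@H](Br)C1 | intermediate
15 | (2S)-2-bromo-3-[(1S,3S,4S)-3-bromo-4-chloro-4-methyl-1-(prop-1-en-2-yl)cyclohexyl]-3-methylbutanal | O=C[C@@H](Br)C(C)(C)[C@@]1(C(C)=C)CC[C@](C)(Cl)[C@@H](Br)C1 | intermediate
16 | (2S,3R,6S,8S,9S)-2,8-dibromo-9-chloro-1,1,9-trimethyl-5-methylidenespiro[5.5]undecan-3-ol; in chamigrane numbering (2S,3S,6S,9R,10S)-2,10-dibromo-3-chlorochamigr-7(14)-en-9-ol | C=C1C[C@@H](O)[C@@H](Br)C(C)(C)[C@]12CC[C@](C)(Cl)[C@@H](Br)C2 | target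

**Step count and risks**

Total step count: 11. Longest linear sequence: 11 steps (1 to 16).

Steps most likely to fail:

Step 11. The ring may close through an open, stepwise transition state with the complexed oxygen equatorial, which would give the wrong carbinol configuration. Methyl transfer from aluminium to the aldehyde or ionisation of the tertiary chloride may also outrun the ene transfer. The fallback no longer asks the ring closure to set C9. It sets out from 15, which is cyclised with the non-alkylating Lewis acid SnCl4 (CH2Cl2, −78 °C) in a Prins-type closure with proton loss from the methyl group. Either carbinol configuration is accepted, and mainly the C9-epimeric bromohydrin F1 is expected. Dess–Martin periodinane (NaHCO3, CH2Cl2) then gives the bromo ketone F2. Reduction with iBu2AlH in toluene at −78 °C should deliver hydride from the equatorial direction, because the axial C11 methyl blocks the axial approach. This gives the axial alcohol cis to bromine, and the route is rejoined at 16.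

Step 2. The catalyst may discriminate poorly between the faces of the hindered exocyclic enoate, or turnover may be slow. The fallback moves the asymmetric event to a desymmetrisation. It sets out from 2, which is heated with 2-(trimethylsilyloxy)buta-1,3-diene (toluene, 110 °C) to give the silyl enol ether F3. Acidic work-up gives the achiral diketo lactone F4. Enantiotopic deprotonation with lithium (R,R)-bis(1-phenylethyl)amide (THF, −100 °C) and trapping with PhNTf2 gives the enol triflate F5. Cross-coupling with MeMgBr under Fe(acac)3 catalysis (THF/NMP, −30 °C) rejoins the route at 4.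

Step 8. The cation at C3 may be captured across the ring by the isopropenyl π bond, may lose a proton, or HCl may add to the isopropenyl group. The fallback masks that alkene during the cation chemistry. It sets out from 12, which is treated with excess anhydrous HCl (CH2Cl2, −20 °C). This converts the tertiary alcohol through the bromonium ion and hydrochlorinates the isopropenyl group in the Markovnikov sense, giving the dichloride F6. Selective E1 loss of HCl from the strained 2-chloropropan-2-yl group (2,6-lutidine, 60 °C) then regenerates the isopropenyl group. Only methyl hydrogens are available there, and the C3 chloride is deactivated by the β-bromine. The route is rejoined at 13.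

**Further compounds**

F1 | step 11 | (2S,3S,6S,8S,9S)-2,8-dibromo-9-chloro-1,1,9-trimethyl-5-methylidenespiro[5.5]undecan-3-ol (C9 epimer of 16 in chamigrane numbering) | C=C1C[C@H](O)[C@@H](Br)C(C)(C)[C@]12CC[C@](C)(Cl)[C@@H](Br)C2
F2 | step 11 | (2S,6S,8S,9S)-2,8-dibromo-9-chloro-1,1,9-trimethyl-5-methylidenespiro[5.5]undecan-3-one | C=C1CC(=O)[C@@H](Br)C(C)(C)[C@]12CC[C@](C)(Cl)[C@@H](Br)C2
F3 | step 2 | 4,4-dimethyl-8-[(trimethylsilyl)oxy]-2-oxaspiro[4.5]dec-7-en-1-one (racemic) | C[Si](C)(C)OC1=CCC2(CC1)C(=O)OCC2(C)C
F4 | step 2 | 4,4-dimethyl-2-oxaspiro[4.5]decane-1,8-dione | O=C1CCC2(CC1)C(=O)OCC2(C)C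
F5 | step 2 | (5R)-4,4-dimethyl-1-oxo-2-oxaspiro[4.5]dec-7-en-8-yl trifluoromethanesulfonate | O=S(=O)(OC1=CC[C@@]2(CC1)C(=O)OCC2(C)C)C(F)(F)F
F6 | step 8 | (1S,2S,4R)-2-bromo-1-chloro-4-(2-chloropropan-2-yl)-1-methyl-4-(2-methylbut-3-en-2-yl)cyclohexane | C=CC(C)(C)[C@@]1(C(C)(C)Cl)CC[C@](C)(Cl)[C@@H](Br)C1
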